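**Plan** (labdane numbering throughout)

- Retrosynthetic cuts: O15–Si, the O3 acetyl and C3–H first; then C4–C18 and the two ring A alkenes; then C9–C10 (ring B), which leads back to a flat arene; the chain is cut at C5–C6, C6=C7 and C8=C9.
- Enabling feature: ring A carries oxygen on C3, the ester carbon C19 on C4 and the methyl-bearing quaternary C10 para to C3, which is a 5-methylsalicylate in disguise; the exocyclic C8=C17 beside C9 is what an allylsilane leaves after reacting through C9.
- Forward order: ring A is taken as a bromosalicylate; the C6–C15 chain is grown from (S)-citronellol and joined at C5–C6 by B-alkyl Suzuki coupling; ring B closes by oxidative dearomatisation with allylsilane capture; ring A is then reduced and methylated.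
- Stereochemistry: C13 from (S)-citronellol; C9/C10 relative configuration from the chair closure of the Z-allylsilane and absolute configuration from a chiral aryl-iodine diacetate; C5 and C4 from dissolving-metal reduction and methylation anti to the C10 methyl; C3 from equatorial hydride delivery.

Key step: step 12

Assumption: the (R,R)-lactamide aryl-iodine diacetate is taken to screen the face of C10 that leads to the 10β-methyl series; if the opposite sense is found, its (S,S) antipode is used with nothing else changed.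

**Route**

Step 1
Reactants: 1 3-bromo-4-methylphenol
Product: 2 2-bromo-4-(methoxymethoxy)-1-methylbenzene
Conditions: NaH, MOMCl, THF, 0 °C to rt
Reagents that add atoms: chloromethyl methyl ether, COCCl
Why: Williamson-type O-alkylation of the sodium phenoxide installs the methoxymethyl ether that serves as the ortho-directing group in the next step.

Step 2
Reactants: 2 2-bromo-4-(methoxymethoxy)-1-methylbenzene
Product: 4 methyl 2-bromo-6-(methoxymethoxy)-3-methylbenzoate, via aryllithium 3 (not isolated)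
Conditions: LiN(i-Pr)2, THF, −78 °C; then ClCO2Me, −78 °C to rt
Reagents that add atoms: methyl chloroformate, COC(=O)Cl
Why: Directed ortho-metalation removes the most acidic ring proton, the one flanked by the acetal oxygen and bromine, with an amide base that does not exchange bromine, and the aryllithium is acylated at −78 °C before it can lose LiBr.

Step 3
Reactants: 4 methyl 2-bromo-6-(methoxymethoxy)-3-methylbenzoate
Product: 5 methyl 2-bromo-6-hydroxy-3-methylbenzoate
Conditions: HCl (cat.), MeOH, 40 °C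
Reagents that add atoms: none
Why: Acid-catalysed acetal methanolysis frees the phenol, while the methyl ester, flanked by two ortho substituents and in methanol, is unchanged.

Step 4
Reactants: 6 (S)-citronellol
Product: 7 triisopropyl{[(3S)-3,7-dimethyloct-6-en-1-yl]oxy}silane
Conditions: i-Pr3SiCl, imidazole, CH2Cl2, rt
Reagents that add atoms: chlorotriisopropylsilane, CC(C)[Si](Cl)(C(C)C)C(C)C
Why: Imidazole-promoted silylation protects O15 with a group that tolerates base, hydride, dissolving metal and the oxidant of the key step.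

Step 5
Reactants: 7 triisopropyl{[(3S)-3,7-dimethyloct-6-en-1-yl]oxy}silane
Product: 9 (4S)-4-methyl-6-[(triisopropylsilyl)oxy]hexanal, via ozonide 8 (not isolated)
Conditions: O3, CH2Cl2, −78 °C; then Me2S, −78 °C to rt
Reagents that add atoms: ozone, [O-][O+]=O
Why: Ozonolysis with reductive work-up cleaves the trisubstituted alkene to the aldehyde whose carbonyl carbon becomes C9, without touching the C13 stereocentre.

Step 6
Reactants: 10 ethyl (triphenylphosphoranylidene)acetate; 11 (iodomethyl)trimethylsilane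
Product: 13 ethyl 2-(triphenylphosphoranylidene)-3-(trimethylsilyl)propanoate, via phosphonium iodide 12 (not isolated)
Conditions: MeCN, 80 °C; then aq. NaOH, CH2Cl2, 0 °C
Reagents that add atoms: none
Why: C-Alkylation of a stabilised phosphorus ylide by a primary α-silyl iodide followed by deprotonation of the phosphonium salt gives the α-substituted stabilised ylide that carries C7, C8 and C17 with silicon in place.

Step 7
Reactants: 9 (4S)-4-methyl-6-[(triisopropylsilyl)oxy]hexanal; 13 ethyl 2-(triphenylphosphoranylidene)-3-(trimethylsilyl)propanoate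
Product: 14 ethyl (2Z,6S)-6-methyl-8-[(triisopropylsilyl)oxy]-2-[(trimethylsilyl)methyl]oct-2-enoate
Conditions: toluene, 90 °C
Reagents that add atoms: none
Why: Wittig olefination with an α-substituted ester-stabilised ylide places the ester trans to the aldehyde-derived chain, so CH2SiMe3 (C17) and C11 end cis on C8=C9 as the later chair closure requires.

Step 8
Reactants: 14 ethyl (2Z,6S)-6-methyl-8-[(triisopropylsilyl)oxy]-2-[(trimethylsilyl)methyl]oct-2-enoate
Product: 15 (2Z,6S)-6-methyl-8-[(triisopropylsilyl)oxy]-2-[(trimethylsilyl)methyl]oct-2-en-1-ol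
Conditions: i-Bu2AlH, CH2Cl2, −78 °C; aq. potassium sodium tartrate
Reagents that add atoms: none
Why: 1,2-Reduction of the conjugated ester by the aluminium hydride gives the allylic alcohol and leaves the allylsilane, the alkene geometry and the silyl ether alone.

Step 9
Reactants: 15 (2Z,6S)-6-methyl-8-[(triisopropylsilyl)oxy]-2-[(trimethylsilyl)methyl]oct-2-en-1-ol
Product: 16 (2Z,6S)-6-methyl-8-[(triisopropylsilyl)oxy]-2-[(trimethylsilyl)methyl]oct-2-enal
Conditions: MnO2, CH2Cl2, rt
Reagents that add atoms: none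
Why: Allylic oxidation with MnO2 is selective for the allylic alcohol and neutral, so the acid-sensitive allylsilane survives.

Step 10
Reactants: 16 (2Z,6S)-6-methyl-8-[(triisopropylsilyl)oxy]-2-[(trimethylsilyl)methyl]oct-2-enal
Product: 17 triisopropyl{[(3S,6Z)-3-methyl-7-[(trimethylsilyl)methyl]nona-6,8-dien-1-yl]oxy}silane
Conditions: Ph3PCH3Br, KOt-Bu, THF, 0 °C
Reagents that add atoms: methyltriphenylphosphonium bromide, C[P+](c1ccccc1)(c1ccccc1)c1ccccc1.[Br-]
Why: Wittig methylenation of the enal gives the 1,3-diene whose terminal vinyl group supplies C6 and C7.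

Step 11
Reactants: 17 triisopropyl{[(3S,6Z)-3-methyl-7-[(trimethylsilyl)methyl]nona-6,8-dien-1-yl]oxy}silane; 5 methyl 2-bromo-6-hydroxy-3-methylbenzoate
Product: 19 methyl 6-hydroxy-3-methyl-2-[(3Z,7S)-7-methyl-3-[(trimethylsilyl)methyl]-9-[(triisopropylsilyl)oxy]non-3-en-1-yl]benzoate, via alkylborane 18 (not isolated)
Conditions: 9-BBN, THF, 0 °C to rt; then 5, Pd(OAc)2, SPhos, K3PO4, H2O, THF, 60 °C
Reagents that add atoms: none
Why: 9-BBN hydroborates only the monosubstituted vinyl terminus of the diene (anti-Markovnikov), and the B-alkyl borane undergoes B-alkyl Suzuki–Miyaura coupling after oxidative addition of the hindered C–Br bond to zerovalent palladium carrying a dialkylbiarylphosphine, forming C5–C6.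

Step 12
Reactants: 19 methyl 6-hydroxy-3-methyl-2-[(3Z,7S)-7-methyl-3-[(trimethylsilyl)methyl]-9-[(triisopropylsilyl)oxy]non-3-en-1-yl]benzoate
Product: 20 methyl 3-oxo-15-[(triisopropylsilyl)oxy]-18-norlabda-1,4,8(17)-trien-19-oate (9αH,10βMe,13S)
Conditions: (R,R)-ArI(OAc)2 (Ar = 2,6-bis[1-(mesitylcarbamoyl)ethoxy]phenyl, preformed, 1.1 equiv), CH2Cl2/(CF3)2CHOH 4:1, −40 °C
Reagents that add atoms: none
Why: Proposed new method: ligand exchange binds O3 to trivalent iodine and two-electron oxidation makes ring A a phenoxonium-type electrophile whose para carbon C10 is attacked by C9, the γ-carbon of the tethered allylsilane, after which the β-silyl cation at C8 loses silicon to leave C8=C17 (intramolecular Hosomi–Sakurai capture). The closest known reaction types are PhI(OAc)2-mediated dearomatisations of phenols in which a tethered allylsilane attacks the para carbon to give spiro dienones, and enantioselective dearomatising spirolactonisations with chiral aryl-iodine reagents, whereas closure to a fused ring at a methyl-bearing para carbon is without precedent. Ring B closes in a 6-endo-trig cation–olefin mode with respect to C8=C9 through a chair in which C6, C7 and C8 span C5 and C9. The chair and the Z alkene hold the C11 chain equatorial, so H9 ends anti to the C10 methyl, while the absolute configuration has to come from the lactamide arms of the iodine reagent still bound to O3 in this weakly ionising medium, and that face selection is the unproven part. The step needs attack at C10 and not at the ortho carbon C4, which the electron-withdrawing and bulky ester on C4 and the cation-stabilising methyl on C10 secure, and it needs oxidation of the phenol and not of the allylsilane, for which the preformed diacetate is used so that no peracid is present.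

Step 13
Reactants: 20 methyl 3-oxo-15-[(triisopropylsilyl)oxy]-18-norlabda-1,4,8(17)-trien-19-oate (9αH,10βMe,13S)
Product: 21 methyl 3-oxo-15-[(triisopropylsilyl)oxy]-18-norlabda-4,8(17)-dien-19-oate (9αH,10βMe,13S)
Conditions: [(Ph3P)CuH]6, H2O, THF, rt
Reagents that add atoms: none
Why: Copper hydride conjugate reduction is governed by access to the β-carbon, so hydride should add to the singly substituted C1 of the C1=C2–C3=O arm and not to the fully substituted C5, and the isolated C8=C17 alkene is inert.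

Step 14
Reactants: 21 methyl 3-oxo-15-[(triisopropylsilyl)oxy]-18-norlabda-4,8(17)-dien-19-oate (9αH,10βMe,13S)
Product: 23 methyl 3-oxo-15-[(triisopropylsilyl)oxy]labd-8(17)-en-19-oate (4αMe,5αH,9αH,10βMe,13S), via lithium enolate 22 (not isolated)
Conditions: Li, t-BuOH (1 equiv), NH3/THF, −78 °C; then MeI, −78 to −33 °C
Reagents that add atoms: iodomethane, CI
Why: Stork reductive alkylation of the 4-carbomethoxy enone protonates C5 on the α face to give the trans ring fusion, and the β-keto ester enolate is methylated at C4 anti to the axial C10 methyl, which leaves the ester axial (β) and the new methyl α.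

Step 15
Reactants: 23 methyl 3-oxo-15-[(triisopropylsilyl)oxy]labd-8(17)-en-19-oate (4αMe,5αH,9αH,10βMe,13S)
Product: 24 methyl 3α-hydroxy-15-[(triisopropylsilyl)oxy]labd-8(17)-en-19-oate
Conditions: LiBH(s-Bu)3, THF, −78 °C; then H2O
Reagents that add atoms: none
Why: The bulky trialkylborohydride reduces the C3 ketone by equatorial attack on the β face, as it does with 4,4-disubstituted 3-oxo terpenoids, giving the axial 3α-alcohol.

Step 16
Reactants: 24 methyl 3α-hydroxy-15-[(triisopropylsilyl)oxy]labd-8(17)-en-19-oate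
Product: 25 methyl 3α-acetoxy-15-[(triisopropylsilyl)oxy]labd-8(17)-en-19-oate
Conditions: Ac2O, DMAP, pyridine, 40 °C
Reagents that add atoms: acetic anhydride, CC(=O)OC(C)=O
Why: DMAP-catalysed acyl transfer esterifies the hindered axial secondary alcohol.

Step 17
Reactants: 25 methyl 3α-acetoxy-15-[(triisopropylsilyl)oxy]labd-8(17)-en-19-oate
Product: 26 methyl (3R,4R,5R,9S,10R,13S)-3-acetoxy-15-hydroxylabd-8(17)-en-19-oate (CNP0230414.1)
Conditions: HF·pyridine, pyridine/THF, 0 °C to rt
Reagents that add atoms: none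
Why: Fluoride-mediated desilylation cleaves the primary silyl ether under buffered conditions that spare the acetate, the methyl ester and the exocyclic alkene.

**Compound list**

1 | 3-bromo-4-methylphenol | Cc1ccc(O)cc1Br | starting material
2 | 2-bromo-4-(methoxymethoxy)-1-methylbenzene | Cc1ccc(OCOC)cc1Br | intermediate
3 | [2-bromo-6-(methoxymethoxy)-3-methylphenyl]lithium | Cc1ccc(OCOC)c([Li])c1Br | intermediate
4 | methyl 2-bromo-6-(methoxymethoxy)-3-methylbenzoate | Cc1ccc(OCOC)c(C(=O)OC)c1Br | intermediate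
5 | methyl 2-bromo-6-hydroxy-3-methylbenzoate | Cc1ccc(O)c(C(=O)OC)c1Br | intermediate
6 | (S)-citronellol, (3S)-3,7-dimethyloct-6-en-1-ol | CC(C)=CCC[C@H](C)CCO | starting material
7 | triisopropyl{[(3S)-3,7-dimethyloct-6-en-1-yl]oxy}silane | CC(C)=CCC[C@H](C)CCO[Si](C(C)C)(C(C)C)C(C)C | intermediate
8 | ozonide of 7, 3,3-dimethyl-5-[(3S)-3-methyl-5-[(triisopropylsilyl)oxy]pentyl]-1,2,4-trioxolane (both configurations at C5 of the ring) | CC1(C)OOC(CC[C@H](C)CCO[Si](C(C)C)(C(C)C)C(C)C)O1 | intermediate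
9 | (4S)-4-methyl-6-[(triisopropylsilyl)oxy]hexanal | O=CCC[C@H](C)CCO[Si](C(C)C)(C(C)C)C(C)C | intermediate
10 | ethyl (triphenylphosphoranylidene)acetate | CCOC(=O)C=P(c1ccccc1)(c1ccccc1)c1ccccc1 | starting material
11 | (iodomethyl)trimethylsilane | C[Si](C)(C)CI | starting material
12 | [1-ethoxy-1-oxo-3-(trimethylsilyl)propan-2-yl]triphenylphosphonium iodide (racemic) | CCOC(=O)C(C[Si](C)(C)C)[P+](c1ccccc1)(c1ccccc1)c1ccccc1.[I-] | intermediate
13 | ethyl 2-(triphenylphosphoranylidene)-3-(trimethylsilyl)propanoate | CCOC(=O)C(C[Si](C)(C)C)=P(c1ccccc1)(c1ccccc1)c1ccccc1 | intermediate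
14 | ethyl (2Z,6S)-6-methyl-8-[(triisopropylsilyl)oxy]-2-[(trimethylsilyl)methyl]oct-2-enoate (ester trans to the chain) | CCOC(=O)/C(C[Si](C)(C)C)=C/CC[C@H](C)CCO[Si](C(C)C)(C(C)C)C(C)C | intermediate
15 | (2Z,6S)-6-methyl-8-[(triisopropylsilyl)oxy]-2-[(trimethylsilyl)methyl]oct-2-en-1-ol | OC/C(C[Si](C)(C)C)=C/CC[C@H](C)CCO[Si](C(C)C)(C(C)C)C(C)C | intermediate
16 | (2Z,6S)-6-methyl-8-[(triisopropylsilyl)oxy]-2-[(trimethylsilyl)methyl]oct-2-enal | O=C/C(C[Si](C)(C)C)=C/CC[C@H](C)CCO[Si](C(C)C)(C(C)C)C(C)C | intermediate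
17 | triisopropyl{[(3S,6Z)-3-methyl-7-[(trimethylsilyl)methyl]nona-6,8-dien-1-yl]oxy}silane | C=C/C(C[Si](C)(C)C)=C/CC[C@H](C)CCO[Si](C(C)C)(C(C)C)C(C)C | intermediate
18 | 9-[(3Z,7S)-7-methyl-3-[(trimethylsilyl)methyl]-9-[(triisopropylsilyl)oxy]non-3-en-1-yl]-9-borabicyclo[3.3.1]nonane | C1CC2CCCC(C1)B2CC/C(C[Si](C)(C)C)=C/CC[C@H](C)CCO[Si](C(C)C)(C(C)C)C(C)C | intermediate
19 | methyl 6-hydroxy-3-methyl-2-[(3Z,7S)-7-methyl-3-[(trimethylsilyl)methyl]-9-[(triisopropylsilyl)oxy]non-3-en-1-yl]benzoate | COC(=O)c1c(O)ccc(C)c1CC/C(C[Si](C)(C)C)=C/CC[C@H](C)CCO[Si](C(C)C)(C(C)C)C(C)C | intermediate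
20 | methyl 3-oxo-15-[(triisopropylsilyl)oxy]-18-norlabda-1,4,8(17)-trien-19-oate; 9α-H, 10β-methyl, 13S | C=C1CCC2=C(C(=O)OC)C(=O)C=C[C@]2(C)[C@H]1CC[C@H](C)CCO[Si](C(C)C)(C(C)C)C(C)C | intermediate
21 | methyl 3-oxo-15-[(triisopropylsilyl)oxy]-18-norlabda-4,8(17)-dien-19-oate; 9α-H, 10β-methyl, 13S | C=C1CCC2=C(C(=O)OC)C(=O)CC[C@]2(C)[C@H]1CC[C@H](C)CCO[Si](C(C)C)(C(C)C)C(C)C | intermediate
22 | lithium enolate (C3–OLi, C3=C4) of methyl 3-oxo-15-[(triisopropylsilyl)oxy]-18-norlabd-8(17)-en-19-oate; 5α-H | C=C1CC[C@@H]2[C@](C)(CCC(O[Li])=C2C(=O)OC)[C@H]1CC[C@H](C)CCO[Si](C(C)C)(C(C)C)C(C)C | intermediate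
23 | methyl 3-oxo-15-[(triisopropylsilyl)oxy]labd-8(17)-en-19-oate; 4α-methyl, 4β-ester, 5α-H, 9α-H, 10β-methyl, 13S | C=C1CC[C@@H]2[C@](C)(CCC(=O)[C@]2(C)C(=O)OC)[C@H]1CC[C@H](C)CCO[Si](C(C)C)(C(C)C)C(C)C | intermediate
24 | methyl 3α-hydroxy-15-[(triisopropylsilyl)oxy]labd-8(17)-en-19-oate | C=C1CC[C@@H]2[C@](C)(CC[C@@H](O)[C@]2(C)C(=O)OC)[C@H]1CC[C@H](C)CCO[Si](C(C)C)(C(C)C)C(C)C | intermediate
25 | methyl 3α-acetoxy-15-[(triisopropylsilyl)oxy]labd-8(17)-en-19-oate | C=C1CC[C@@H]2[C@](C)(CC[C@@H](OC(C)=O)[C@]2(C)C(=O)OC)[C@H]1CC[C@H](C)CCO[Si](C(C)C)(C(C)C)C(C)C | intermediate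
26 | methyl (3R,4R,5R,9S,10R,13S)-3-acetoxy-15-hydroxylabd-8(17)-en-19-oate; 3α-OAc, 4α-methyl, 4β-ester, 5α-H, 9α-H, 10β-methyl | C=C1CC[C@@H]2[C@](C)(CC[C@@H](OC(C)=O)[C@]2(C)C(=O)OC)[C@H]1CC[C@H](C)CCO | target

**Step count and risks**

Total step count: 17. Longest linear sequence: 13 steps (from 6 through steps 4, 5 and 7 to 17).

The three steps most likely to fail:

Step 12. The chiral iodine reagent may not discriminate the two faces of C10 well enough, so that ring B forms in both absolute senses; the reagent may also oxidise the allylsilane instead of the phenol, or solvent or acetate may capture C10 before C9 does. The fallback uses known chemistry, an epoxide-initiated and allylsilane-terminated cation–olefin bicyclisation whose absolute configuration comes from a Sharpless epoxidation. It sets out from diene 17, used as its borane 18, and comes back to the route at 23. Pent-4-yn-1-ol is carboaluminated (AlMe3, Cp2ZrCl2 cat., then I2) to (E)-5-iodo-4-methylpent-4-en-1-ol F1, which Dess–Martin periodinane oxidises to (E)-5-iodo-4-methylpent-4-enal F2. Still–Gennari olefination with methyl 2-[bis(2,2,2-trifluoroethoxy)phosphoryl]propanoate (KN(SiMe3)2, 18-crown-6, THF, −78 °C) gives methyl (2Z,6E)-7-iodo-2,6-dimethylhepta-2,6-dienoate F3, and i-Bu2AlH reduces it to (2Z,6E)-7-iodo-2,6-dimethylhepta-2,6-dien-1-ol F4. Sharpless asymmetric epoxidation (Ti(Oi-Pr)4, D-(−)-diethyl tartrate, t-BuOOH, −20 °C) should give the (2R,3S)-epoxy alcohol F5, which is silylated (Et3SiCl, imidazole) to the triethylsilyl ether F6. B-alkyl Suzuki coupling of 18 with F6 (PdCl2(dppf), AsPh3, Cs2CO3, DMF/THF/H2O, rt) forms C5–C6 and gives the epoxy triene F7. MeAlCl2 in CH2Cl2 at −78 °C should then close rings A and B through a chair–chair fold, in which the Z-oxymethyl group ends axial on C4 and the allylsilane leaves C8=C17, to give the 3β-hydroxy 19-silyl ether F8. Methanolysis of the triethylsilyl ether (pyridinium p-toluenesulfonate, MeOH) gives the 3β,19-diol F9, Dess–Martin oxidation the 3-oxo-19-aldehyde F10, Pinnick oxidation (NaClO2, NaH2PO4, 2-methylbut-2-ene) the 3-oxo-19-oic acid F11, and Me3SiCHN2 in MeOH/toluene the methyl ester 23; steps 15 to 17 follow unchanged.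

Step 13. Hydride may be delivered to the doubly activated C5 in competition with C1, or both ring A alkenes may be reduced. The fallback puts electron transfer before hydride; it sets out from dienone 20 and comes back at 23. Li (2.2 equiv) with t-BuOH (1 equiv) in NH3/THF at −78 °C should reduce the most electron-poor alkene C4=C5 regardless of steric access and give the cross-conjugated lithium enolate F12 with C1=C2 intact. Methyl iodide alkylates C4 to give methyl 3-oxo-15-[(triisopropylsilyl)oxy]labda-1,8(17)-dien-19-oate F13, and [(Ph3P)CuH]6 then reduces the only remaining enone alkene C1=C2 to 23.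

Step 11. Oxidative addition and transmetalation may be slow at the C–Br bond flanked by the ester and the methyl group, and the free phenol may interfere with the borane or the base. The fallback is a Negishi coupling of a silyl-protected bromide; it sets out from 17 and 5 and comes back at 19. Hydroboration of 17 with 9-BBN and oxidation (NaOH, H2O2) gives the homoallylic alcohol F14, Appel-type iodination (I2, PPh3, imidazole) the iodide F15, and zinc insertion (Zn dust, LiCl, THF, 40 °C) the alkylzinc iodide F16, used without isolation. Bromide 5 is silylated (t-BuMe2SiCl, imidazole) to the aryl silyl ether F17. Negishi coupling of F16 with F17 (Pd(OAc)2, CPhos, THF, rt) gives the coupled aryl silyl ether F18, and K2CO3 in MeOH removes the aryl silyl group, leaving the alkyl triisopropylsilyl ether, to give 19.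

**Further compounds**

F1 | step 12 | (E)-5-iodo-4-methylpent-4-en-1-ol | OCCC/C(C)=C/I
F2 | step 12 | (E)-5-iodo-4-methylpent-4-enal | O=CCC/C(C)=C/I
F3 | step 12 | methyl (2Z,6E)-7-iodo-2,6-dimethylhepta-2,6-dienoate | COC(=O)/C(C)=C\CC/C(C)=C/I
F4 | step 12 | (2Z,6E)-7-iodo-2,6-dimethylhepta-2,6-dien-1-ol | OC/C(C)=C\CC/C(C)=C/I
F5 | step 12 | [(2R,3S)-3-[(E)-4-iodo-3-methylbut-3-en-1-yl]-2-methyloxiran-2-yl]methanol | OC[C@@]1(C)O[C@H]1CC/C(C)=C/I
F6 | step 12 | triethyl{[(2R,3S)-3-[(E)-4-iodo-3-methylbut-3-en-1-yl]-2-methyloxiran-2-yl]methoxy}silane | CC[Si](CC)(CC)OC[C@@]1(C)O[C@H]1CC/C(C)=C/I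
F7 | step 12 | epoxy triene, (3S,4R)-3,4-epoxy-19-[(triethylsilyl)oxy]-15-[(triisopropylsilyl)oxy]-17-(trimethylsilyl)-4,5:9,10-disecolabda-5(10)E,8Z-diene, 13S | CC[Si](CC)(CC)OC[C@@]1(C)O[C@H]1CC/C(C)=C/CC/C(C[Si](C)(C)C)=C/CC[C@H](C)CCO[Si](C(C)C)(C(C)C)C(C)C
F8 | step 12 | 19-[(triethylsilyl)oxy]-15-[(triisopropylsilyl)oxy]labd-8(17)-en-3β-ol | C=C1CC[C@@H]2[C@](C)(CC[C@H](O)[C@]2(C)CO[Si](CC)(CC)CC)[C@H]1CC[C@H](C)CCO[Si](C(C)C)(C(C)C)C(C)C
F9 | step 12 | 15-[(triisopropylsilyl)oxy]labd-8(17)-ene-3β,19-diol | C=C1CC[C@@H]2[C@](C)(CC[C@H](O)[C@]2(C)CO)[C@H]1CC[C@H](C)CCO[Si](C(C)C)(C(C)C)C(C)C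
F10 | step 12 | 3-oxo-15-[(triisopropylsilyl)oxy]labd-8(17)-en-19-al | C=C1CC[C@@H]2[C@](C)(CCC(=O)[C@]2(C)C=O)[C@H]1CC[C@H](C)CCO[Si](C(C)C)(C(C)C)C(C)C
F11 | step 12 | 3-oxo-15-[(triisopropylsilyl)oxy]labd-8(17)-en-19-oic acid | C=C1CC[C@@H]2[C@](C)(CCC(=O)[C@]2(C)C(=O)O)[C@H]1CC[C@H](C)CCO[Si](C(C)C)(C(C)C)C(C)C
F12 | step 13 | lithium enolate (C3–OLi, C3=C4) of methyl 3-oxo-15-[(triisopropylsilyl)oxy]-18-norlabda-1,8(17)-dien-19-oate, 5α-H | C=C1CC[C@@H]2[C@](C)(C=CC(O[Li])=C2C(=O)OC)[C@H]1CC[C@H](C)CCO[Si](C(C)C)(C(C)C)C(C)C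
F13 | step 13 | methyl 3-oxo-15-[(triisopropylsilyl)oxy]labda-1,8(17)-dien-19-oate | C=C1CC[C@@H]2[C@](C)(C=CC(=O)[C@]2(C)C(=O)OC)[C@H]1CC[C@H](C)CCO[Si](C(C)C)(C(C)C)C(C)C
F14 | step 11 | (3Z,7S)-7-methyl-3-[(trimethylsilyl)methyl]-9-[(triisopropylsilyl)oxy]non-3-en-1-ol | OCC/C(C[Si](C)(C)C)=C/CC[C@H](C)CCO[Si](C(C)C)(C(C)C)C(C)C
F15 | step 11 | {[(3S,6Z)-9-iodo-3-methyl-7-[(trimethylsilyl)methyl]non-6-en-1-yl]oxy}triisopropylsilane | ICC/C(C[Si](C)(C)C)=C/CC[C@H](C)CCO[Si](C(C)C)(C(C)C)C(C)C
F16 | step 11 | [(3Z,7S)-7-methyl-3-[(trimethylsilyl)methyl]-9-[(triisopropylsilyl)oxy]non-3-en-1-yl]zinc iodide | I[Zn]CC/C(C[Si](C)(C)C)=C/CC[C@H](C)CCO[Si](C(C)C)(C(C)C)C(C)C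
F17 | step 11 | methyl 2-bromo-6-[(tert-butyldimethylsilyl)oxy]-3-methylbenzoate | COC(=O)c1c(O[Si](C)(C)C(C)(C)C)ccc(C)c1Br
F18 | step 11 | methyl 6-[(tert-butyldimethylsilyl)oxy]-3-methyl-2-[(3Z,7S)-7-methyl-3-[(trimethylsilyl)methyl]-9-[(triisopropylsilyl)oxy]non-3-en-1-yl]benzoate | COC(=O)c1c(O[Si](C)(C)C(C)(C)C)ccc(C)c1CC/C(C[Si](C)(C)C)=C/CC[C@H](C)CCO[Si](C(C)C)(C(C)C)C(C)C
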